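**Plan**

1. Ring numbering used below: C1 = ring C=O, C2 (Me) and C3 = oxirane carbons, C4 = CH2, C5 = side-chain carbon, C6 = acyloxy carbon. The retrosynthesis cuts the O–O bond (Schenck ene), the two side-chain C–C(=O) bonds (carbonylative Stille on a vinylstannane made from a C5 ethynyl group), the oxirane oxygen, the tiglate, and then the ring bonds C4–C5 and C1–C2 together.
2. Enabling feature: C6 (O) and C5 (side chain) are trans and C6 carries the C1 carbonyl, so C1–C6–C5 is a latent trans-glycidic ester. The epoxy ketone hides the enone C1–C2(Me)=C3–C4, i.e. a crotyl anion acylated at its γ-carbon; a phenylsulfonyl group on C4 lets this one three-carbon unit make both bonds.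
3. Forward: Sharpless oxirane on an enynol (a temporary ring, not in the target) → glycidate 6 → one-flask epoxide opening/γ-acylation with crotyl sulfone 8 closes the carbocycle (step 5) → sulfone and silyl helpers removed → tiglate → a temporary C1 carbinol directs the C2–C3 oxirane → the alkyne becomes the α-methylene prenyl ketone → C1 reoxidised → hydroperoxide last.
4. Stereochemistry: C5 and C6 both come from the Sharpless epoxide (inversion at C5, retention at C6). The C1 carbinol is set by axial hydride delivery and C2/C3 by hydroxyl-directed epoxidation from it. The (E)-enone comes from the ene reaction and the tiglate from the (E)-acid.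

Key step: step 5

Remark: commercial (2E)-pent-2-en-4-yn-1-ol and (2E)-1-bromobut-2-ene are taken as single (E)-isomers; the double bond of 8 is remade inside the ring in step 5, so its geometry has no consequence.

**Route**

Step 1
Reactants: 1 (2E)-pent-2-en-4-yn-1-ol
Product: 3 (2E)-5-(trimethylsilyl)pent-2-en-4-yn-1-ol, via bis-silyl ether 2 (not isolated)
Conditions: EtMgBr (2.2 equiv), THF, 0 °C to rt; Me3SiCl (2.2 equiv); 1 M HCl
Reagents that add atoms: chlorotrimethylsilane, C[Si](C)(C)Cl
Why: Acetylide C-silylation: the magnesium alkoxide–acetylide is silylated at oxygen and carbon and the acid work-up cleaves only the labile O–Si bond, leaving a silyl cap that later keeps nucleophiles off the alkyne terminus; no stereocentre is formed.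

Step 2
Reactants: 3 (2E)-5-(trimethylsilyl)pent-2-en-4-yn-1-ol
Product: 4 {(2R,3R)-3-[(trimethylsilyl)ethynyl]oxiran-2-yl}methanol
Conditions: Ti(OiPr)4 (10 mol%), D-(−)-diethyl tartrate (12 mol%), t-BuOOH, 4 Å molecular sieves, CH2Cl2, −20 °C
Reagents that add atoms: tert-butyl hydroperoxide, CC(C)(C)OO
Why: Sharpless asymmetric epoxidation: with D-(−)-diethyl tartrate the titanium–tartrate complex should deliver the peroxide oxygen to the alkene face that gives the (2R,3R)-trans-epoxide, which fixes what become C5 and C6 of the ring, while the alkyne is not touched.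

Step 3
Reactants: 4 {(2R,3R)-3-[(trimethylsilyl)ethynyl]oxiran-2-yl}methanol
Product: 6 methyl (2S,3R)-3-[(trimethylsilyl)ethynyl]oxirane-2-carboxylate, via glycidic acid 5 (not isolated)
Conditions: TEMPO (20 mol%), PhI(OAc)2 (2.2 equiv), MeCN/H2O, rt; then Me3SiCHN2, toluene/MeOH, 0 °C
Reagents that add atoms: water, O; (trimethylsilyl)diazomethane, C[Si](C)(C)C=[N+]=[N-]
Why: Oxoammonium (TEMPO) oxidation of the primary alcohol through the aldehyde hydrate to the acid, then neutral O-methylation by the diazoalkane, should leave the oxirane and its two stereocentres untouched.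

Step 4
Reactants: 7 (2E)-1-bromobut-2-ene
Product: 8 [(2E)-but-2-en-1-ylsulfonyl]benzene
Conditions: PhSO2Na, DMF, rt
Reagents that add atoms: sodium benzenesulfinate, [Na+].[O-]S(=O)c1ccccc1
Why: SN2 S-alkylation of the sulfinate by the primary allylic bromide gives the sulfone, whose sulfonyl group is the removable activating group that lets C4 act as a carbanion twice.

Step 5
Reactants: 8 [(2E)-but-2-en-1-ylsulfonyl]benzene; 6 methyl (2S,3R)-3-[(trimethylsilyl)ethynyl]oxirane-2-carboxylate
Product: 11 (5S,6S)-6-hydroxy-2-methyl-4-(phenylsulfonyl)-5-[(trimethylsilyl)ethynyl]cyclohex-2-en-1-one, via ring-opened hydroxy ester 9 (not isolated), via deconjugated vinyl sulfone 10 (not isolated)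
Conditions: 8, n-BuLi, THF, −78 °C; 6, BF3·OEt2, −78 °C; LiN(iPr)2 (3 equiv), −78 to 0 °C; aq NH4Cl; Et3N (cat.), CH2Cl2, rt
Reagents that add atoms: none
Why: Proposed new method: lithiated allyl sulfone 8 should open the BF3-activated oxirane of 6 at C5 by SN2 attack (new bond C4–C5, giving 9), and the added amide base then regenerates the sulfonyl-stabilised allyl anion at C4, which can reach the ester only through its γ-carbon C2, so that a Claisen-type acylation (new bond C1–C2) expels methoxide and closes the carbocycle. The closest known reaction types are the BF3-promoted opening of epoxides by α-sulfonyl carbanions and the Dieckmann-type intramolecular acylation of sulfonyl carbanions by esters; their union in one flask as a [3+3] annulation with acylation at the γ-carbon of the allyl anion has no direct precedent. The six-membered ring closes by 6-exo-trig attack of C2 on the ester carbonyl, the α-attack from C4 being ruled out because it would make a four-membered ring. C5 is the only new stereocentre that is kept and it is set by inversion at the epoxide carbon, while C6 retains the glycidate configuration, so the trans-epoxide of step 2 becomes the trans C5/C6 pair; C4 and the transient C2 centre are erased in steps 5 and 6. The step needs epoxide opening before ester acylation (BF3 activation at −78 °C, where sulfonyl carbanions acylate esters only slowly), attack at C5 and not at C6 or the alkyne terminus (propargylic activation at C5, the ester deactivating C6 towards Lewis-acid-assisted opening, the silyl cap shielding the alkyne), and a driving force for ring closure (the doubly activated C2–H of the product is deprotonated at once, and Et3N finally equilibrates the kinetic isomer 10 to the conjugated enone 11).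

Step 6
Reactants: 11 (5S,6S)-6-hydroxy-2-methyl-4-(phenylsulfonyl)-5-[(trimethylsilyl)ethynyl]cyclohex-2-en-1-one
Product: 13 (5S,6S)-5-ethynyl-6-hydroxy-2-methylcyclohex-2-en-1-one, via silyl-capped deconjugated enone 12 (not isolated)
Conditions: SmI2 (2.2 equiv), THF/MeOH, −78 °C; then K2CO3 (0.2 equiv), MeOH, 0 °C
Reagents that add atoms: none
Why: Reductive desulfonylation of a vinylogous β-keto sulfone: electron transfer from SmI2 to the enone should expel the γ-sulfinate and methanol protonates the dienolate, after which K2CO3 in methanol returns the double bond to conjugation and protodesilylates the alkyne; C5 is not enolisable and C6 is already in its stable trans arrangement.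

Step 7
Reactants: 13 (5S,6S)-5-ethynyl-6-hydroxy-2-methylcyclohex-2-en-1-one
Product: 14 (1S,6S)-6-ethynyl-3-methyl-2-oxocyclohex-3-en-1-yl (2E)-2-methylbut-2-enoate
Conditions: (E)-2-methylbut-2-enoic acid, DCC, DMAP (cat.), CH2Cl2, 0 °C to rt
Reagents that add atoms: (E)-2-methylbut-2-enoic acid (tiglic acid), OC(=O)/C(C)=C/C
Why: Steglich esterification of the secondary α-ketol under near-neutral conditions avoids ketene formation from an acid chloride and keeps the stable (E)-geometry of the tiglate; no stereocentre changes.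

Step 8
Reactants: 14 (1S,6S)-6-ethynyl-3-methyl-2-oxocyclohex-3-en-1-yl (2E)-2-methylbut-2-enoate
Product: 15 (1S,2S,6S)-6-ethynyl-2-hydroxy-3-methylcyclohex-3-en-1-yl (2E)-2-methylbut-2-enoate
Conditions: NaBH4, CeCl3·7H2O, MeOH, −78 °C; AcOH
Reagents that add atoms: none
Why: Luche 1,2-reduction: with the C5 and C6 substituents equatorial the small hydride should add axially to C1, anti to the axial C6–H, to give the all-equatorial alcohol whose hydroxyl is cis to the C5 ethynyl group and trans to the ester (as carvone gives cis-carveol), the low temperature and acidic quench suppressing 1,2-acyl migration.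

Step 9
Reactants: 15 (1S,2S,6S)-6-ethynyl-2-hydroxy-3-methylcyclohex-3-en-1-yl (2E)-2-methylbut-2-enoate
Product: 16 (1R,2R,3S,4S,6S)-4-ethynyl-2-hydroxy-1-methyl-7-oxabicyclo[4.1.0]heptan-3-yl (2E)-2-methylbut-2-enoate
Conditions: VO(acac)2 (5 mol%), t-BuOOH, CH2Cl2, 0 °C
Reagents that add atoms: tert-butyl hydroperoxide, CC(C)(C)OO
Why: Hydroxyl-directed vanadium-catalysed epoxidation: the allylic C1 hydroxyl binds the vanadium peroxide and delivers oxygen syn to itself, i.e. to the face cis to the C5 substituent that nucleophilic epoxidation of the enone would not favour, while the electron-poor tiglate and the alkyne are inert.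

Step 10
Reactants: 16 (1R,2R,3S,4S,6S)-4-ethynyl-2-hydroxy-1-methyl-7-oxabicyclo[4.1.0]heptan-3-yl (2E)-2-methylbut-2-enoate
Product: 17 (1R,2R,3S,4R,6S)-2-hydroxy-1-methyl-4-[1-(tributylstannyl)ethenyl]-7-oxabicyclo[4.1.0]heptan-3-yl (2E)-2-methylbut-2-enoate
Conditions: Bu3SnH, Mo(CO)3(CNtBu)3 (5 mol%), hydroquinone (cat.), THF, 55 °C
Reagents that add atoms: tributyltin hydride, CCCC[SnH](CCCC)CCCC
Why: Molybdenum-catalysed hydrostannation of a terminal alkyne should add Sn–H syn with tin on the internal carbon, giving the 1,1-disubstituted vinylstannane under neutral, non-radical conditions (hydroquinone) that spare the oxirane and the ester.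

Step 11
Reactants: 17 (1R,2R,3S,4R,6S)-2-hydroxy-1-methyl-4-[1-(tributylstannyl)ethenyl]-7-oxabicyclo[4.1.0]heptan-3-yl (2E)-2-methylbut-2-enoate
Product: 18 (1R,2R,3S,4S,6S)-2-hydroxy-1-methyl-4-(6-methyl-3-oxohepta-1,5-dien-2-yl)-7-oxabicyclo[4.1.0]heptan-3-yl (2E)-2-methylbut-2-enoate
Conditions: 1-chloro-3-methylbut-2-ene, CO (3 atm), PdCl2(MeCN)2 (5 mol%), THF, 50 °C
Reagents that add atoms: 1-chloro-3-methylbut-2-ene (prenyl chloride), CC(C)=CCCl; carbon monoxide, [C-]#[O+]
Why: Stille carbonylative coupling: oxidative addition of the allylic chloride, CO insertion at the primary allyl terminus and transmetalation from the vinylstannane should give the allyl vinyl ketone with the prenyl double bond kept in the β,γ-position, the substrate being carried as the C1 alcohol because palladium catalysts can isomerise α,β-epoxy ketones.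

Step 12
Reactants: 18 (1R,2R,3S,4S,6S)-2-hydroxy-1-methyl-4-(6-methyl-3-oxohepta-1,5-dien-2-yl)-7-oxabicyclo[4.1.0]heptan-3-yl (2E)-2-methylbut-2-enoate
Product: 19 (1S,3S,4S,6S)-1-methyl-4-(6-methyl-3-oxohepta-1,5-dien-2-yl)-2-oxo-7-oxabicyclo[4.1.0]heptan-3-yl (2E)-2-methylbut-2-enoate
Conditions: Dess–Martin periodinane, NaHCO3, CH2Cl2, 0 °C to rt
Reagents that add atoms: none
Why: Dess–Martin oxidation of the secondary C1 alcohol under buffered conditions should restore the epoxy ketone without epimerising C6 or moving the β,γ-double bond into conjugation.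

Step 13
Reactants: 19 (1S,3S,4S,6S)-1-methyl-4-(6-methyl-3-oxohepta-1,5-dien-2-yl)-2-oxo-7-oxabicyclo[4.1.0]heptan-3-yl (2E)-2-methylbut-2-enoate
Product: 20 (1S,3S,4S,6S)-4-[(4E)-6-hydroperoxy-6-methyl-3-oxohepta-1,4-dien-2-yl]-1-methyl-2-oxo-7-oxabicyclo[4.1.0]heptan-3-yl (2E)-2-methylbut-2-enoate
Conditions: O2, visible light, tetraphenylporphyrin (cat.), CH2Cl2, −20 °C
Reagents that add atoms: dioxygen, O=O
Why: Schenck ene reaction: singlet oxygen attacks the only electron-rich alkene and should abstract the allylic hydrogen that is also α to the ketone, which moves the double bond into conjugation as the (E)-enone and leaves the tertiary hydroperoxide; the secondary hydroperoxide from methyl abstraction is the expected minor isomer to be removed.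

**Compound list**

1 | (2E)-pent-2-en-4-yn-1-ol | C#C/C=C/CO | starting material
2 | trimethyl{[(2E)-5-(trimethylsilyl)pent-2-en-4-yn-1-yl]oxy}silane | C[Si](C)(C)C#C/C=C/CO[Si](C)(C)C | intermediate
3 | (2E)-5-(trimethylsilyl)pent-2-en-4-yn-1-ol | C[Si](C)(C)C#C/C=C/CO | intermediate
4 | {(2R,3R)-3-[(trimethylsilyl)ethynyl]oxiran-2-yl}methanol | OC[C@H]1O[C@@H]1C#C[Si](C)(C)C | intermediate
5 | (2S,3R)-3-[(trimethylsilyl)ethynyl]oxirane-2-carboxylic acid | OC(=O)[C@H]1O[C@@H]1C#C[Si](C)(C)C | intermediate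
6 | methyl (2S,3R)-3-[(trimethylsilyl)ethynyl]oxirane-2-carboxylate | COC(=O)[C@H]1O[C@@H]1C#C[Si](C)(C)C | intermediate
7 | (2E)-1-bromobut-2-ene | C/C=C/CBr | starting material
8 | [(2E)-but-2-en-1-ylsulfonyl]benzene | C/C=C/CS(=O)(=O)c1ccccc1 | intermediate
9 | methyl (2S,3S,5E)-2-hydroxy-4-(phenylsulfonyl)-3-[(trimethylsilyl)ethynyl]hept-5-enoate (C4 epimers) | COC(=O)[C@@H](O)[C@H](C#C[Si](C)(C)C)C(/C=C/C)S(=O)(=O)c1ccccc1 | intermediate
10 | (5S,6S)-6-hydroxy-2-methyl-4-(phenylsulfonyl)-5-[(trimethylsilyl)ethynyl]cyclohex-3-en-1-one (C2 epimers) | C[Si](C)(C)C#C[C@@H]1C(S(=O)(=O)c2ccccc2)=CC(C)C(=O)[C@H]1O | intermediate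
11 | (5S,6S)-6-hydroxy-2-methyl-4-(phenylsulfonyl)-5-[(trimethylsilyl)ethynyl]cyclohex-2-en-1-one (C4 epimers) | C[Si](C)(C)C#C[C@@H]1C(S(=O)(=O)c2ccccc2)C=C(C)C(=O)[C@H]1O | intermediate
12 | (5S,6S)-6-hydroxy-2-methyl-5-[(trimethylsilyl)ethynyl]cyclohex-3-en-1-one (C2 epimers) | C[Si](C)(C)C#C[C@@H]1C=CC(C)C(=O)[C@H]1O | intermediate
13 | (5S,6S)-5-ethynyl-6-hydroxy-2-methylcyclohex-2-en-1-one | C#C[C@@H]1CC=C(C)C(=O)[C@H]1O | intermediate
14 | (1S,6S)-6-ethynyl-3-methyl-2-oxocyclohex-3-en-1-yl (2E)-2-methylbut-2-enoate | C#C[C@@H]1CC=C(C)C(=O)[C@H]1OC(=O)/C(C)=C/C | intermediate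
15 | (1S,2S,6S)-6-ethynyl-2-hydroxy-3-methylcyclohex-3-en-1-yl (2E)-2-methylbut-2-enoate | C#C[C@@H]1CC=C(C)[C@H](O)[C@H]1OC(=O)/C(C)=C/C | intermediate
16 | (1R,2R,3S,4S,6S)-4-ethynyl-2-hydroxy-1-methyl-7-oxabicyclo[4.1.0]heptan-3-yl (2E)-2-methylbut-2-enoate | C#C[C@@H]1C[C@@H]2O[C@]2(C)[C@H](O)[C@H]1OC(=O)/C(C)=C/C | intermediate
17 | (1R,2R,3S,4R,6S)-2-hydroxy-1-methyl-4-[1-(tributylstannyl)ethenyl]-7-oxabicyclo[4.1.0]heptan-3-yl (2E)-2-methylbut-2-enoate | CCCC[Sn](CCCC)(CCCC)C(=C)[C@@H]1C[C@@H]2O[C@]2(C)[C@H](O)[C@H]1OC(=O)/C(C)=C/C | intermediate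
18 | (1R,2R,3S,4S,6S)-2-hydroxy-1-methyl-4-(6-methyl-3-oxohepta-1,5-dien-2-yl)-7-oxabicyclo[4.1.0]heptan-3-yl (2E)-2-methylbut-2-enoate | C=C(C(=O)CC=C(C)C)[C@@H]1C[C@@H]2O[C@]2(C)[C@H](O)[C@H]1OC(=O)/C(C)=C/C | intermediate
19 | (1S,3S,4S,6S)-1-methyl-4-(6-methyl-3-oxohepta-1,5-dien-2-yl)-2-oxo-7-oxabicyclo[4.1.0]heptan-3-yl (2E)-2-methylbut-2-enoate | C=C(C(=O)CC=C(C)C)[C@@H]1C[C@@H]2O[C@]2(C)C(=O)[C@H]1OC(=O)/C(C)=C/C | intermediate
20 | (1S,3S,4S,6S)-4-[(4E)-6-hydroperoxy-6-methyl-3-oxohepta-1,4-dien-2-yl]-1-methyl-2-oxo-7-oxabicyclo[4.1.0]heptan-3-yl (2E)-2-methylbut-2-enoate (CNP0284595.1) | C=C(C(=O)/C=C/C(C)(C)OO)[C@@H]1C[C@@H]2O[C@]2(C)C(=O)[C@H]1OC(=O)/C(C)=C/C | target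

**Count and risks**

Total step count: 13. Longest linear sequence: 12 steps (steps 1–3 and 5–13; step 4 makes the second partner of step 5).

Steps most likely to fail:

1. Step 5 (Proposed new method). What may go wrong: acylation of the sulfonyl carbanion by the ester before the oxirane opens, opening at C6 or conjugate opening through the alkyne, or failure of the allyl anion to acylate through its γ-carbon. Fallback with known reactions, from 3 back to 13: MnO2 (CH2Cl2) oxidises 3 to (2E)-5-(trimethylsilyl)pent-2-en-4-ynal F1. F1 and tert-butyl 3-oxopentanoate undergo Michael addition under diphenylprolinol trimethylsilyl ether catalysis (the enantiomer that leads the nucleophile to the Re face of the enal β-carbon; PhCO2H, toluene, rt), and TsOH (toluene, 80 °C) then closes the ring by aldol condensation to tert-butyl (6S)-3-methyl-2-oxo-6-[(trimethylsilyl)ethynyl]cyclohex-3-ene-1-carboxylate F2 (the same bonds C4–C5 and C1–C2, but with the carbonyl on C3). Under the same conditions F2 loses isobutene and CO2 to give (5S)-2-methyl-5-[(trimethylsilyl)ethynyl]cyclohex-2-en-1-one F3. H2O2/NaOH in MeOH gives (1S,4S,6S)-4-ethynyl-1-methyl-7-oxabicyclo[4.1.0]heptan-2-one F4 (the silyl group is lost). Wharton transposition (N2H4·H2O, AcOH, MeOH) moves the oxygen to C1 in (1S,5R)-5-ethynyl-2-methylcyclohex-2-en-1-ol F5, and MnO2 gives (5R)-5-ethynyl-2-methylcyclohex-2-en-1-one F6. Mn(OAc)3 (benzene, reflux) acetoxylates C6 trans to the ethynyl group to give (1S,6S)-6-ethynyl-3-methyl-2-oxocyclohex-3-en-1-yl acetate F7, and K2CO3/MeOH then gives 13.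

2. Step 10. What may go wrong: tin adding to the terminal carbon, which gives the linear (E)-stannane instead of the branched one. Fallback, from 16 back to 17: hydrosilylation with Et3SiH and [Cp*Ru(MeCN)3]PF6 (CH2Cl2, 0 °C), which puts silicon on the internal carbon of terminal alkynes, gives (1R,2R,3S,4R,6S)-2-hydroxy-1-methyl-4-[1-(triethylsilyl)ethenyl]-7-oxabicyclo[4.1.0]heptan-3-yl (2E)-2-methylbut-2-enoate F10. Iododesilylation with N-iodosuccinimide in (CF3)2CHOH gives (1R,2R,3S,4R,6S)-2-hydroxy-4-(1-iodoethenyl)-1-methyl-7-oxabicyclo[4.1.0]heptan-3-yl (2E)-2-methylbut-2-enoate F11. Stannylation with (Bu3Sn)2 and PdCl2(PPh3)2 (toluene, 60 °C) gives 17.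

3. Step 8. What may go wrong: hydride delivery to the other face of C1 (through the conformer with an axial acyloxy group), or acyl migration from the C6 oxygen to the new C1 hydroxyl. Fallback, from 13 back to 16: Me4NBH(OAc)3 (MeCN/AcOH, −30 °C) is bound by the free C6 hydroxyl and delivers hydride to C1 from the same face, giving (1S,2S,6S)-6-ethynyl-3-methylcyclohex-3-ene-1,2-diol F8. VO(acac)2/t-BuOOH epoxidises syn to the allylic C1 hydroxyl to (1R,2R,3S,4S,6S)-4-ethynyl-1-methyl-7-oxabicyclo[4.1.0]heptane-2,3-diol F9. (E)-2-Methylbut-2-enoyl chloride with 2,4,6-collidine (CH2Cl2, −40 °C) acylates the less hindered C6 hydroxyl (the C1 hydroxyl sits next to the fully substituted oxirane carbon) to give 16.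

**Further compounds**

F1 | step 5 | (2E)-5-(trimethylsilyl)pent-2-en-4-ynal | C[Si](C)(C)C#C/C=C/C=O
F2 | step 5 | tert-butyl (6S)-3-methyl-2-oxo-6-[(trimethylsilyl)ethynyl]cyclohex-3-ene-1-carboxylate (C1 epimers) | C[Si](C)(C)C#C[C@@H]1C(C(=O)OC(C)(C)C)C(=O)C(C)=CC1
F3 | step 5 | (5S)-2-methyl-5-[(trimethylsilyl)ethynyl]cyclohex-2-en-1-one | C[Si](C)(C)C#C[C@@H]1CC(=O)C(C)=CC1
F4 | step 5 | (1S,4S,6S)-4-ethynyl-1-methyl-7-oxabicyclo[4.1.0]heptan-2-one | C#C[C@@H]1CC(=O)[C@@]2(C)O[C@H]2C1
F5 | step 5 | (1S,5R)-5-ethynyl-2-methylcyclohex-2-en-1-ol | C#C[C@@H]1CC=C(C)[C@@H](O)C1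
F6 | step 5 | (5R)-5-ethynyl-2-methylcyclohex-2-en-1-one | C#C[C@@H]1CC=C(C)C(=O)C1
F7 | step 5 | (1S,6S)-6-ethynyl-3-methyl-2-oxocyclohex-3-en-1-yl acetate | C#C[C@@H]1CC=C(C)C(=O)[C@H]1OC(C)=O
F8 | step 8 | (1S,2S,6S)-6-ethynyl-3-methylcyclohex-3-ene-1,2-diol | C#C[C@@H]1CC=C(C)[C@H](O)[C@H]1O
F9 | step 8 | (1R,2R,3S,4S,6S)-4-ethynyl-1-methyl-7-oxabicyclo[4.1.0]heptane-2,3-diol | C#C[C@@H]1C[C@@H]2O[C@]2(C)[C@H](O)[C@H]1O
F10 | step 10 | (1R,2R,3S,4R,6S)-2-hydroxy-1-methyl-4-[1-(triethylsilyl)ethenyl]-7-oxabicyclo[4.1.0]heptan-3-yl (2E)-2-methylbut-2-enoate | CC[Si](CC)(CC)C(=C)[C@@H]1C[C@@H]2O[C@]2(C)[C@H](O)[C@H]1OC(=O)/C(C)=C/C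
F11 | step 10 | (1R,2R,3S,4R,6S)-2-hydroxy-4-(1-iodoethenyl)-1-methyl-7-oxabicyclo[4.1.0]heptan-3-yl (2E)-2-methylbut-2-enoate | C=C(I)[C@@H]1C[C@@H]2O[C@]2(C)[C@H](O)[C@H]1OC(=O)/C(C)=C/C
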